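Benzofuran numbering (O1, C2, C3, C3a, C4–C7, C7a) is used for the ring system; primed locants refer to the phloroglucinol ring of phloretin. Compounds are numbered as follows: 1 phloretin, 2 tri-O-benzylphloretin, 3 2',4'-dihydroxyacetophenone, 4 its dibenzyl ether, 5 the arylglyoxal, 6 sodium p-toluenesulfinate, 7 carbinol, 8 sulfone, 9 4-(benzyloxy)benzyl chloride, 10 sulfonium salt, 11 benzylide, 12 quinone methide, 13 betaine, 14 trans-dihydrobenzofuran, 15 hexa-O-benzyl benzofuran, 16 target.

## Analysis of the target

Target 16 is an achiral benzofuran in which a furan ring (O1, C2, C3, C3a, C7a) is fused to a phloroglucinol-type benzene ring (ring A, C3a–C7a). C2 carries a 4-hydroxyphenyl group, C3 a 2,4-dihydroxybenzoyl group, C4 and C6 free hydroxyls and C7 a 3-(4-hydroxyphenyl)propanoyl chain; only C5 bears hydrogen. There is no stereocentre, so any stereochemistry created on the way has only to be removable. The sensitive features are six phenolic hydroxyls on electron-rich rings, two aryl ketones each flanked by an ortho hydroxyl, and an enolisable methylene next to the C7 ketone; the final deprotection therefore has to be neutral and non-oxidising. The difficulty is twofold. The furan must be closed onto the one phloroglucinol oxygen that lies next to the acyl-bearing C7, and the furan must carry aryl at C2 and aroyl at C3, the reverse of the pattern that condensations of phenols with 1,3-dicarbonyl compounds deliver most easily. The strategy rests on two observations. Ring A with its three oxygens and the C7 chain is phloretin (1), with C3' becoming C3a and O2' becoming O1. C2 is a single carbon bonded to O1, to C3 and to an aryl group, so it can be brought in as one benzylic carbon that acts first as a nucleophile and then as an electrophile toward the four-atom unit O1–C7a–C3a–C3, which with the aroyl group on C3 is the ortho-quinone methide 12.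

## Retrosynthetic reasoning

**16 to 15.** The six O–benzyl bonds are cut first. One kind of protecting group on all six phenols keeps the end game to a single operation, and benzyl ethers tolerate the acid, the carbonate base, the ylide and the quinone oxidant used earlier. They are removed by neutral hydrogenolysis, which spares the acylphloroglucinol from the Lewis acids that alkyl ethers would demand. The forward reaction has to cleave six ethers without reducing the furan C2=C3 bond or either ketone.

**15 to 14.** The C2=C3 double bond is traced back to the 2,3-dihydrobenzofuran 14. A one-carbon annulation onto a quinone methide necessarily leaves C2 and C3 tetrahedral, and aromatisation of the furan is a downhill oxidation. The gain is that both stereocentres of 14 are erased, so the diastereoselectivity of the annulation is of no consequence. The forward reaction must remove hydride from C2 (benzylic and next to oxygen) and a proton from C3 (next to the ketone) without oxidising the benzyl ethers.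

**14 to 8 and 10.** Both ring bonds of C2 are cut, O1–C2 and C2–C3. C2 is the only furan atom that belongs neither to the phloretin skeleton nor to the aroyl unit, so this cut divides the molecule into two fragments that are each a short sequence from commercial material. The carbon set free must bond first to electrophilic C3 and then to nucleophilic O1, which is the reactivity profile of the sulfonium benzylide 11, formed from salt 10. What remains is quinone methide 12, whose phenoxide after conjugate addition (betaine 13) is placed to close the five-membered ring. Because 12 cannot be stored, it is masked as sulfone 8, from which base releases it. Cutting at C2 rather than at C3–C3a keeps the ring closure ionic and fixes O1 as the oxygen ortho to the side arm.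

**8 to 2, 5 and 6.** The C3–C3a bond and the C3–S bond are cut. C3 is at the aldehyde oxidation level and carries the ketone as neighbour, so it corresponds to the aldehyde carbon of arylglyoxal 5. Ring A of 2 is a phloroglucinol and attacks that carbon as an electron-rich arene; the benzylic oxygen is then exchanged for the sulfonyl group of 6. The forward reaction has to substitute at C3', ortho to the free hydroxyl, and not at C5'.

**2 to 1.** Three O–benzyl bonds are cut. The hydroxyl left free is the one hydrogen-bonded to the ketone, which is the oxygen needed later both as trigger for quinone methide formation and as O1.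

**5 to 4 to 3.** The aldehyde carbon of 5 is the methyl carbon of acetophenone 4 after Riley oxidation, and 4 is the dibenzyl ether of 3.

**10 to 9.** The benzylic C–S bond is cut; the salt arises by S-alkylation of a dialkyl sulfide with benzylic chloride 9.

## Alternatives that were turned down

**Alternative 1:** Ring A is built onto a preformed furan by a Danheiser benzannulation, cutting C7–C7a, C6–C7, C4–C5 and C3a–C4.
- **Key step:** Irradiation of the furyl diazoketone A2 with ethoxyacetylene A3 should trigger a photochemical Wolff rearrangement, a [2+2] cycloaddition with the alkyne, a four-electron ring opening and a six-electron electrocyclisation onto the furan double bond, giving the 6-ethoxy-4-hydroxybenzofuran A1.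
- **For:** The furan oxygen is placed relative to the ring oxygens by construction, the C4 hydroxyl is differentiated from the C6 oxygen, and the 2-aryl/3-aroyl pattern is settled on a simple furan.
- **Against:** A1 has hydrogen at C7, so the propanoyl chain must be added later by an acylation that has to choose C7 over C5, both flanked by oxygen. A2 needs a multistep synthesis of a trisubstituted furan and contains a diaryl ketone chromophore that competes for the light. The methyl and ethyl ethers call for BBr3-type cleavage on a molecule with two ketones.
- **Comparison:** Alternative 1 is stronger on regiocontrol of ring A, since the chosen route depends on electrophilic substitution at C3' of 2. The chosen route offers instead ring A and its acyl chain intact from 1, hydrogenolysable protection, and roughly half the step count.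

**Alternative 2:** The dihydrobenzofuran is obtained from a six-membered flavene by oxidative ring contraction, the C3–C3a bond being formed by a 1,2-shift.
- **Key step:** PhI(OH)OTs in methanol activates the C3=C4 bond of the 4-aryl-2H-chromene A5; the fused aryl carbon migrates from C4 to C3 as the iodine group leaves, and the C4 cation ends as the ketone, giving trans-dihydrobenzofuran A4.
- **For:** A5 comes from classical chalcone chemistry, the 2-aryl/3-aroyl pattern is correct, and the migration is stereospecific.
- **Against:** The 2,4-dimethoxyphenyl group on C4 is itself an excellent migrating group, and its shift would give no ring contraction. Hypervalent iodine reagents also attack trimethoxyarenes. A4 again lacks the C7 chain and carries five methyl ethers, and it still needs dehydrogenation.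
- **Comparison:** The two routes are equal in passing through a dihydro stage. Alternative 2 is stronger in setting the trans configuration stereospecifically, which is of no value here. The chosen route replaces a selectivity that rests on migratory aptitude by one that rests on the fixed ortho relationship of hydroxyl and side arm, and it is shorter.

**Alternative 3:** O1–C2 and C3–C3a are cut, joining phenol 2 to the diaryl ynone A7.
- **Key step:** The free phenol of 2 adds to the β-carbon of A7 to give the aryloxy enone A8; Pd(OAc)2 with Cu(OAc)2 then couples the enone α-carbon with the ortho aryl C–H to give A6, which is identical with 15.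
- **For:** This is the shortest route. It reaches the protected target directly, with no stereocentre, no sulfone and no dehydrogenation, and O1 is fixed just as unambiguously.
- **Against:** The phenol of 2 is hydrogen-bonded and flanked on both sides, and A7 carries a donor aryl group on its β-carbon, so the conjugate addition is slow and reversible. The oxidative coupling asks divalent palladium to metalate a crowded C–H and join it to a trisubstituted enol ether carbon at high temperature. The substrate offers competing ketone-directed ortho C–H bonds and six benzyl ethers.
- **Comparison:** Alternative 3 is clearly stronger on step economy, by about three steps. The chosen route offers bond formations that are ionic, run at ambient temperature and each have an identifiable driving force (rearomatisation, then loss of a neutral sulfide), with the C3–C3a bond made early by a substitution matched to the polarity of ring A.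

Key step: step 6

## Route

Assumption: glyoxal 5 is handled as its hydrate, which should release the free aldehyde under the acidic conditions of step 4; compounds 7, 8, 13 and 14 are racemic.

Step 1
Reactants: 1 phloretin
Product: 2 4,4',6'-tri-O-benzylphloretin, 1-[2,4-bis(benzyloxy)-6-hydroxyphenyl]-3-[4-(benzyloxy)phenyl]propan-1-one
Conditions: BnBr (3.1 equiv), K2CO3, acetone, reflux
Reagents that add atoms: benzyl bromide, BrCc1ccccc1
Why: Williamson etherification; the 4'-, 4- and one ortho hydroxyl are alkylated, while the remaining ortho hydroxyl is locked in a hydrogen bond to the ketone and should stay free when the bromide is limited to three equivalents.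

Step 2
Reactants: 3 2',4'-dihydroxyacetophenone
Product: 4 2',4'-bis(benzyloxy)acetophenone
Conditions: BnBr (2.5 equiv), K2CO3, DMF, 80 °C
Reagents that add atoms: benzyl bromide, BrCc1ccccc1
Why: Williamson etherification; the chelated 2'-hydroxyl is alkylated as well under forcing conditions with excess bromide in a dipolar aprotic solvent.

Step 3
Reactants: 4 2',4'-bis(benzyloxy)acetophenone
Product: 5 [2,4-bis(benzyloxy)phenyl]glyoxal, 2-[2,4-bis(benzyloxy)phenyl]-2-oxoacetaldehyde (isolated as the hydrate)
Conditions: SeO2, 1,4-dioxane–H2O, 100 °C
Reagents that add atoms: selenium dioxide (SeO2), O=[Se]=O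
Why: Riley oxidation of an aryl methyl ketone to the arylglyoxal through the enol; benzyl aryl ethers are inert to SeO2 under these conditions.

Step 4
Reactants: 2 4,4',6'-tri-O-benzylphloretin; 5 [2,4-bis(benzyloxy)phenyl]glyoxal; 6 sodium p-toluenesulfinate
Product: 8 3'-{2-[2,4-bis(benzyloxy)phenyl]-1-[(4-methylphenyl)sulfonyl]-2-oxoethyl}-4,4',6'-tri-O-benzylphloretin (racemic; one enantiomer drawn), via carbinol 7 (not isolated)
Conditions: 6 (3 equiv), HCO2H–CH2Cl2, rt
Reagents that add atoms: none
Why: Three-component Mannich-type sulfonylalkylation of a phenol: acid-promoted Friedel–Crafts hydroxyalkylation of 2 by the aldehyde carbon of 5 at C3' gives carbinol 7, which ionises to the oxygen-stabilised benzylic cation and is trapped at sulfur by the sulfinate. C3' is favoured because it lies between the free hydroxyl and one benzyloxy group whereas C5' lies between two benzyloxy groups, and the excess of 6 should intercept the cation before a second molecule of 2 does.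

Step 5
Reactants: 9 4-(benzyloxy)benzyl chloride
Product: 10 [4-(benzyloxy)benzyl]dimethylsulfonium tetrafluoroborate
Conditions: Me2S (excess), NaBF4, acetone, rt
Reagents that add atoms: dimethyl sulfide, CSC; sodium tetrafluoroborate (NaBF4), [Na+].F[B-](F)(F)F
Why: S-Alkylation of dimethyl sulfide by the activated 4-alkoxybenzyl chloride (SN2 with SN1 character); NaCl separates from acetone, and the non-nucleophilic counter-ion is chosen over chloride to prevent the reverse dealkylation that benzylic sulfonium halides undergo.

Step 6
Reactants: 8 sulfone; 10 [4-(benzyloxy)benzyl]dimethylsulfonium tetrafluoroborate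
Product: 14 1-{(2S*,3S*)-4,6-bis(benzyloxy)-3-[2,4-bis(benzyloxy)benzoyl]-2-[4-(benzyloxy)phenyl]-2,3-dihydro-1-benzofuran-7-yl}-3-[4-(benzyloxy)phenyl]propan-1-one (2,3-trans; racemic; the 2S,3S enantiomer drawn), via sulfonium benzylide 11 (not isolated), via aroyl ortho-quinone methide 12 (not isolated), via sulfonium phenoxide betaine 13 (not isolated)
Conditions: 10 (1.5 equiv), Cs2CO3 (3 equiv), CH2Cl2–MeCN, 0 °C to rt
Reagents that add atoms: none
Why: Cs2CO3 deprotonates the chelated phenol of 8, whose phenoxide expels p-toluenesulfinate in a 1,4-elimination to give quinone methide 12, and the same base reversibly deprotonates 10 at its benzylic carbon to benzylide 11. The ylide carbon adds to the exocyclic carbon of 12 (C2–C3 bond), a conjugate addition driven by rearomatisation of ring A, to give betaine 13. The phenoxide oxygen of 13 then displaces dimethyl sulfide at C2 in an intramolecular SN2 reaction (5-exo-tet, O1–C2 bond), which closes the dihydrofuran ring. The closest known reaction type is the [4+1] annulation of ortho-quinone methides, released in situ from 2-(1-sulfonylalkyl)phenols, with sulfur ylides to trans-2,3-dihydrobenzofurans; here the quinone methide bears an aroyl group on its exocyclic carbon and the ylide is a benzylide. C2 and C3 are both created in this step: the anti betaine should close faster and C3–H, lying next to the aryl ketone, can epimerise, so the trans isomer with aryl and aroyl on opposite faces should prevail, but step 7 removes both centres and a cis/trans mixture would serve equally. The step needs attack of 11 on the quinone methide carbon and not on either ketone (epoxide formation); this is secured by the far higher electrophilicity of the transient aroyl-activated quinone methide, by the aromatic stabilisation gained, and by the hindered ortho-disubstituted nature of both ketones. It also needs O1 to be the 2'-oxygen, which is secured because that oxygen alone is free and ortho to the side arm.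

Step 7
Reactants: 14 trans-dihydrobenzofuran
Product: 15 1-{4,6-bis(benzyloxy)-3-[2,4-bis(benzyloxy)benzoyl]-2-[4-(benzyloxy)phenyl]-1-benzofuran-7-yl}-3-[4-(benzyloxy)phenyl]propan-1-one
Conditions: DDQ (1.5 equiv), 1,4-dioxane, 80 °C
Reagents that add atoms: none
Why: Quinone dehydrogenation: DDQ abstracts hydride from C2, whose cation is stabilised by O1 and the 4-benzyloxyphenyl group, and loss of the acidic C3 proton next to the ketone gives the aromatic furan, removing both stereocentres. Benzyl aryl ethers are not expected to be cleaved by DDQ under these conditions.

Step 8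
Reactants: 15 hexa-O-benzyl benzofuran
Product: 16 1-[3-(2,4-dihydroxybenzoyl)-4,6-dihydroxy-2-(4-hydroxyphenyl)-1-benzofuran-7-yl]-3-(4-hydroxyphenyl)propan-1-one (CNP0181782.0)
Conditions: H2 (1 atm), 10% Pd/C, EtOAc–MeOH, rt
Reagents that add atoms: none
Why: Hydrogenolysis of six benzyl aryl ethers over palladium on carbon; under neutral conditions at ambient pressure the benzofuran C2=C3 bond and the two aryl ketones, which become hydrogen-bonded to the liberated ortho hydroxyls, are expected to survive.

## Compound list

1 | phloretin | O=C(CCc1ccc(O)cc1)c1c(O)cc(O)cc1O | starting material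
2 | 4,4',6'-tri-O-benzylphloretin | O=C(CCc1ccc(OCc2ccccc2)cc1)c1c(O)cc(OCc2ccccc2)cc1OCc1ccccc1 | intermediate
3 | 2',4'-dihydroxyacetophenone | CC(=O)c1ccc(O)cc1O | starting material
4 | 2',4'-bis(benzyloxy)acetophenone | CC(=O)c1ccc(OCc2ccccc2)cc1OCc1ccccc1 | intermediate
5 | [2,4-bis(benzyloxy)phenyl]glyoxal | O=CC(=O)c1ccc(OCc2ccccc2)cc1OCc1ccccc1 | intermediate
6 | sodium p-toluenesulfinate | Cc1ccc(S(=O)[O-])cc1.[Na+] | starting material
7 | 3'-{2-[2,4-bis(benzyloxy)phenyl]-1-hydroxy-2-oxoethyl}-4,4',6'-tri-O-benzylphloretin (racemic; one enantiomer drawn) | O=C(CCc1ccc(OCc2ccccc2)cc1)c1c(O)c([C@H](O)C(=O)c2ccc(OCc3ccccc3)cc2OCc2ccccc2)c(OCc2ccccc2)cc1OCc1ccccc1 | intermediate (not isolated)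
8 | 3'-{2-[2,4-bis(benzyloxy)phenyl]-1-[(4-methylphenyl)sulfonyl]-2-oxoethyl}-4,4',6'-tri-O-benzylphloretin (racemic; one enantiomer drawn) | O=C(CCc1ccc(OCc2ccccc2)cc1)c1c(O)c([C@H](C(=O)c2ccc(OCc3ccccc3)cc2OCc2ccccc2)S(=O)(=O)c2ccc(C)cc2)c(OCc2ccccc2)cc1OCc1ccccc1 | intermediate
9 | 4-(benzyloxy)benzyl chloride | ClCc1ccc(OCc2ccccc2)cc1 | starting material
10 | [4-(benzyloxy)benzyl]dimethylsulfonium tetrafluoroborate | C[S+](C)Cc1ccc(OCc2ccccc2)cc1.F[B-](F)(F)F | intermediate
11 | dimethylsulfonium [4-(benzyloxy)phenyl]methylide | C[S+](C)[CH-]c1ccc(OCc2ccccc2)cc1 | intermediate (not isolated)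
12 | 3,5-bis(benzyloxy)-6-{2-[2,4-bis(benzyloxy)phenyl]-2-oxoethylidene}-2-{3-[4-(benzyloxy)phenyl]propanoyl}cyclohexa-2,4-dien-1-one (alkene geometry not defined) | O=C(CCc1ccc(OCc2ccccc2)cc1)C1=C(OCc2ccccc2)C=C(OCc2ccccc2)C(=CC(=O)c2ccc(OCc3ccccc3)cc2OCc2ccccc2)C1=O | intermediate (not isolated)
13 | zwitterion of the 2'-phenoxide carrying at C3' a CH(aroyl)–CH[4-(benzyloxy)phenyl](SMe2+) arm (diastereomer mixture; configuration not defined) | O=C(CCc1ccc(OCc2ccccc2)cc1)c1c([O-])c(C(C(=O)c2ccc(OCc3ccccc3)cc2OCc2ccccc2)C(c2ccc(OCc3ccccc3)cc2)[S+](C)C)c(OCc2ccccc2)cc1OCc1ccccc1 | intermediate (not isolated)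
14 | trans-2,3-dihydro hexa-O-benzyl ether of the target (racemic; 2S,3S drawn) | O=C(CCc1ccc(OCc2ccccc2)cc1)c1c(OCc2ccccc2)cc(OCc2ccccc2)c2c1O[C@H](c1ccc(OCc3ccccc3)cc1)[C@H]2C(=O)c1ccc(OCc2ccccc2)cc1OCc1ccccc1 | intermediate
15 | hexa-O-benzyl ether of the target | O=C(CCc1ccc(OCc2ccccc2)cc1)c1c(OCc2ccccc2)cc(OCc2ccccc2)c2c(C(=O)c3ccc(OCc4ccccc4)cc3OCc3ccccc3)c(-c3ccc(OCc4ccccc4)cc3)oc12 | intermediate
16 | CNP0181782.0 | O=C(CCc1ccc(O)cc1)c1c(O)cc(O)c2c(C(=O)c3ccc(O)cc3O)c(-c3ccc(O)cc3)oc12 | target

## Step count and least certain steps

Total: 8 steps. Longest linear sequence: 6 steps (3 → 4 → 5 → 8 → 14 → 15 → 16; steps 2, 3, 4, 6, 7, 8).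

**Step 6 (key step).**
- **Risk:** Both reactive partners are transient and are released by the same weak base at different rates. The benzylic sulfonium salt is much less acidic than the acyl-stabilised salts usual in this annulation, so the ylide may form too slowly and the quinone methide would then be lost to self-condensation. The phenoxide of 8 may also be alkylated at oxygen by 10 acting as a benzylating agent, and betaine 13 may lose the sulfide by elimination instead of substitution.
- **Fallback:** This sets out from 8 and returns at 15, so that step 7 is no longer needed. Treatment of 8 with PPh3 and Cs2CO3 in CH2Cl2 should release 12 and trap it at the exocyclic carbon; proton transfer gives the keto-stabilised phosphorus ylide, 1-[2,4-bis(benzyloxy)phenyl]-2-aryl-2-(triphenylphosphoranylidene)ethanone F1, in which the aryl group is the 2'-hydroxy ring of 2. O-Acylation of its phenol with 4-(benzyloxy)benzoyl chloride and Et3N gives the aryl ester F2. Heating F2 in toluene should close the furan by intramolecular Wittig olefination of the ester carbonyl, which delivers C2 at the acyl oxidation level and gives 15 directly.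

**Step 4.**
- **Risk:** Substitution may occur at C5' instead of C3', since the same three oxygens stabilise both sigma complexes and the preference rests on sterics. Carbinol 7 or sulfone 8 may cyclise in acid by attack of the hydroxyl on the aroyl ketone and dehydrate to a wrongly substituted benzofuran. A second molecule of 2 may capture the benzylic cation.
- **Fallback:** This sets out from 2 and returns at 8 and makes no compound outside the list. Phenol 2 is converted with EtMgBr in toluene–CH2Cl2 into its bromomagnesium phenoxide, and anhydrous 5 is added. The magnesium-bound aldehyde is delivered through a six-membered chelate to the only free ortho carbon, which makes the hydroxyalkylation ortho-specific; 7 is isolated. The hydroxyl of 7 is then exchanged for the sulfonyl group with p-toluenesulfinic acid (from 6) and catalytic TsOH in CH2Cl2 at rt to give 8.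

**Step 7.**
- **Risk:** Hydride abstraction may compete at the benzylic methylene of the propanoyl chain, giving the enone, and at benzyl ether methylenes, giving oxidative debenzylation. The desired abstraction at C2 is slowed by the adjacent aroyl group. Dehydrogenation of the chain would be repaired by the hydrogenation in step 8; loss of benzyl groups would not.
- **Fallback:** This sets out from 14 and returns at 15. Deprotonation at C3 with LiN(SiMe3)2 in THF at −78 °C and trapping with PhSeCl on the face opposite the C2 aryl group gives the 3-(phenylselanyl) derivative F3, with selenium cis to the C2 hydrogen. Oxidation with H2O2 in CH2Cl2 at 0 °C and syn elimination of the selenoxide give 15.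

**Step 8.**
- **Risk:** Cleavage of the hindered ethers at C4 and C6 may be incomplete. On prolonged exposure the diaryl ketone may be reduced or the furan C2=C3 bond saturated.
- **Fallback:** This sets out from 15, returns at 16 and makes no compound outside the list. Non-reductive debenzylation with BCl3 and pentamethylbenzene as cation scavenger in CH2Cl2 at −78 °C is used. It presupposes that step 7 left the propanoyl chain saturated.

## Further compounds

F1 | step 6 | 3'-{2-[2,4-bis(benzyloxy)phenyl]-2-oxo-1-(triphenylphosphoranylidene)ethyl}-4,4',6'-tri-O-benzylphloretin | O=C(CCc1ccc(OCc2ccccc2)cc1)c1c(O)c(C(C(=O)c2ccc(OCc3ccccc3)cc2OCc2ccccc2)=P(c2ccccc2)(c2ccccc2)c2ccccc2)c(OCc2ccccc2)cc1OCc1ccccc1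
F2 | step 6 | 2'-O-[4-(benzyloxy)benzoyl] ester of F1 | O=C(CCc1ccc(OCc2ccccc2)cc1)c1c(OC(=O)c2ccc(OCc3ccccc3)cc2)c(C(C(=O)c2ccc(OCc3ccccc3)cc2OCc2ccccc2)=P(c2ccccc2)(c2ccccc2)c2ccccc2)c(OCc2ccccc2)cc1OCc1ccccc1
F3 | step 7 | 3-(phenylselanyl) derivative of 14, selenium cis to the C2 hydrogen (racemic; one enantiomer drawn) | O=C(CCc1ccc(OCc2ccccc2)cc1)c1c(OCc2ccccc2)cc(OCc2ccccc2)c2c1O[C@H](c1ccc(OCc3ccccc3)cc1)[C@]2([Se]c1ccccc1)C(=O)c1ccc(OCc2ccccc2)cc1OCc1ccccc1
F0 | step 4 | none | none
F0 | step 8 | none | none
A1 | alternative 1 | (2,4-dimethoxyphenyl)[6-ethoxy-4-hydroxy-2-(4-methoxyphenyl)benzofuran-3-yl]methanone | CCOc1cc(O)c2c(C(=O)c3ccc(OC)cc3OC)c(-c3ccc(OC)cc3)oc2c1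
A2 | alternative 1 | 2-diazo-1-[4-(2,4-dimethoxybenzoyl)-5-(4-methoxyphenyl)furan-2-yl]ethan-1-one | [N-]=[N+]=CC(=O)c1cc(C(=O)c2ccc(OC)cc2OC)c(-c2ccc(OC)cc2)o1
A3 | alternative 1 | ethoxyacetylene | CCOC#C
A4 | alternative 2 | trans-(2,4-dimethoxyphenyl)[4,6-dimethoxy-2-(4-methoxyphenyl)-2,3-dihydrobenzofuran-3-yl]methanone (racemic; one enantiomer drawn) | O1[C@H](c2ccc(OC)cc2)[C@@H](C(=O)c2ccc(OC)cc2OC)c2c(OC)cc(OC)cc21
A5 | alternative 2 | 4-(2,4-dimethoxyphenyl)-5,7-dimethoxy-2-(4-methoxyphenyl)-2H-chromene (racemic) | COc1ccc(C2C=C(c3ccc(OC)cc3OC)c3c(OC)cc(OC)cc3O2)cc1
A6 | alternative 3 | hexa-O-benzyl ether of the target (identical with 15) | O=C(CCc1ccc(OCc2ccccc2)cc1)c1c(OCc2ccccc2)cc(OCc2ccccc2)c2c(C(=O)c3ccc(OCc4ccccc4)cc3OCc3ccccc3)c(-c3ccc(OCc4ccccc4)cc3)oc12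
A7 | alternative 3 | 1-[2,4-bis(benzyloxy)phenyl]-3-[4-(benzyloxy)phenyl]prop-2-yn-1-one | O=C(C#Cc1ccc(OCc2ccccc2)cc1)c1ccc(OCc2ccccc2)cc1OCc1ccccc1
A8 | alternative 3 | 2'-O-{3-[2,4-bis(benzyloxy)phenyl]-1-[4-(benzyloxy)phenyl]-3-oxoprop-1-enyl}-4,4',6'-tri-O-benzylphloretin (alkene geometry not defined) | O=C(C=C(Oc1cc(OCc2ccccc2)cc(OCc2ccccc2)c1C(=O)CCc1ccc(OCc2ccccc2)cc1)c1ccc(OCc2ccccc2)cc1)c1ccc(OCc2ccccc2)cc1OCc1ccccc1
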